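**Assumption:** the target SMILES has no stereodescriptor and the molecule has no stereocentre; the hindered aryl–naphthyl axis is left unspecified, so no enantiocontrol is needed. The route is designed on paper and has not been run.

## Retrosynthetic overview

1. Target 20 ⇐ tetrabenzyl naphthol 19 by hydrogenolysis of four aryl benzyl ethers.
2. Ring B (the naphthol ring, the only ring made; the benzene rings A, C and D are bought) ⇐ intramolecular aldol condensation and aromatisation of keto-benzophenone 17.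
3. 17 ⇐ decarboxylation of β-keto ester 15 ⇐ crossed Claisen condensation of arylacetate 9 (rings A and C) with acyl chloride 13 (ring D); this is the key fragment-joining C–C bond.
4. 9 ⇐ bromobenzophenone 8 by ester-enolate arylation ⇐ aryllithium from 5 plus bromoaldehyde 3 (from syringaldehyde), then oxidation.
5. 13 ⇐ 3-(3,4-dihydroxyphenyl)propanoic acid by benzylation, saponification and chlorination.

## Route

Step 1
Reactants: 1 syringaldehyde (4-hydroxy-3,5-dimethoxybenzaldehyde)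
Product: 2 4-(benzyloxy)-3,5-dimethoxybenzaldehyde
Conditions: BnBr (1.2 equiv), K2CO3, DMF, 60 °C
Reagents that add atoms: benzyl bromide, BrCc1ccccc1
Why: Williamson ether synthesis on the only phenol masks the future ring A hydroxyl as a hydrogenolysable benzyl ether.

Step 2
Reactants: 2 4-(benzyloxy)-3,5-dimethoxybenzaldehyde
Product: 3 4-(benzyloxy)-2-bromo-3,5-dimethoxybenzaldehyde
Conditions: NBS (1.05 equiv), MeCN, rt to 40 °C, dark
Reagents that add atoms: N-bromosuccinimide, O=C1CCC(=O)N1Br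
Why: Electrophilic aromatic bromination; the two free ring positions are equivalent and activated by ortho and para methoxy groups, so only one monobromide can form.

Step 3
Reactants: 4 4-bromo-3-methoxyphenol
Product: 5 4-(benzyloxy)-1-bromo-2-methoxybenzene
Conditions: BnBr (1.1 equiv), K2CO3, acetone, reflux
Reagents that add atoms: benzyl bromide, BrCc1ccccc1
Why: Williamson ether synthesis protects the ring C phenol before the organolithium step.

Step 4
Reactants: 5 4-(benzyloxy)-1-bromo-2-methoxybenzene, 3 4-(benzyloxy)-2-bromo-3,5-dimethoxybenzaldehyde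
Product: 7 racemic [4-(benzyloxy)-2-bromo-3,5-dimethoxyphenyl][4-(benzyloxy)-2-methoxyphenyl]methanol, via aryllithium 6 (not isolated)
Conditions: n-BuLi (1.0 equiv), THF, −78 °C; then 3, −78 to −20 °C; aq. NH4Cl
Reagents that add atoms: none
Why: Bromine–lithium exchange followed by 1,2-addition of the aryllithium to the aldehyde, which is much faster than exchange with the hindered bromide of 3; the carbinol centre is racemic and is erased in step 5.

Step 5
Reactants: 7 racemic [4-(benzyloxy)-2-bromo-3,5-dimethoxyphenyl][4-(benzyloxy)-2-methoxyphenyl]methanol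
Product: 8 [4-(benzyloxy)-2-bromo-3,5-dimethoxyphenyl][4-(benzyloxy)-2-methoxyphenyl]methanone
Conditions: Dess–Martin periodinane (1.3 equiv), CH2Cl2, rt
Reagents that add atoms: none
Why: Dess–Martin oxidation of a doubly benzylic secondary alcohol to the diaryl ketone is mild and leaves ethers and the aryl bromide untouched.

Step 6
Reactants: 8 [4-(benzyloxy)-2-bromo-3,5-dimethoxyphenyl][4-(benzyloxy)-2-methoxyphenyl]methanone
Product: 9 tert-butyl 2-{3-(benzyloxy)-6-[4-(benzyloxy)-2-methoxybenzoyl]-2,4-dimethoxyphenyl}acetate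
Conditions: BrZnCH2CO2t-Bu (1.5 equiv), Pd2(dba)3 (2.5 mol %), XPhos (10 mol %), THF, 50 °C
Reagents that add atoms: tert-butyl 2-(bromozincio)acetate, CC(C)(C)OC(=O)C[Zn]Br
Why: Negishi-type palladium-catalysed α-arylation of an ester with a Reformatsky reagent; oxidative addition to zerovalent palladium is helped by the ortho ketone, and the neutral zinc enolate does not attack the hindered diaryl ketone.

Step 7
Reactants: 10 3-(3,4-dihydroxyphenyl)propanoic acid
Product: 11 benzyl 3-[3,4-bis(benzyloxy)phenyl]propanoate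
Conditions: BnBr (3.5 equiv), K2CO3, DMF, 60 °C
Reagents that add atoms: benzyl bromide, BrCc1ccccc1
Why: Exhaustive O-alkylation (Williamson etherification plus carboxylate alkylation) protects the catechol of ring D in one operation.

Step 8
Reactants: 11 benzyl 3-[3,4-bis(benzyloxy)phenyl]propanoate
Product: 12 3-[3,4-bis(benzyloxy)phenyl]propanoic acid
Conditions: NaOH, THF/MeOH/H2O, 40 °C; then aq. HCl
Reagents that add atoms: sodium hydroxide, [Na+].[OH-]
Why: Saponification cleaves only the ester; aryl benzyl ethers are stable to hydroxide.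

Step 9
Reactants: 12 3-[3,4-bis(benzyloxy)phenyl]propanoic acid
Product: 13 3-[3,4-bis(benzyloxy)phenyl]propanoyl chloride
Conditions: (COCl)2 (1.3 equiv), cat. DMF, CH2Cl2, 0 °C to rt
Reagents that add atoms: oxalyl chloride, O=C(Cl)C(=O)Cl
Why: Vilsmeier-catalysed acid chloride formation gives a reactive acyl donor under conditions that do not touch the benzyl ethers.

Step 10
Reactants: 9 tert-butyl 2-{3-(benzyloxy)-6-[4-(benzyloxy)-2-methoxybenzoyl]-2,4-dimethoxyphenyl}acetate, 13 3-[3,4-bis(benzyloxy)phenyl]propanoyl chloride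
Product: 15 racemic tert-butyl 2-{3-(benzyloxy)-6-[4-(benzyloxy)-2-methoxybenzoyl]-2,4-dimethoxyphenyl}-5-[3,4-bis(benzyloxy)phenyl]-3-oxopentanoate, via lithium enolate 14 (not isolated)
Conditions: LiN(SiMe3)2 (2.1 equiv), THF, −78 °C; then 13 (1.1 equiv), −78 to 0 °C; aq. NH4Cl
Reagents that add atoms: none
Why: Crossed Claisen condensation (C-acylation of an ester enolate): the benzylic ester CH2 is the only acidic site of 9, the silylamide neither adds to nor reduces the diaryl ketone, and the second equivalent of base holds the β-keto ester as its enolate so acylation stops; the new centre is racemic and is lost in step 11.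

Step 11
Reactants: 15 racemic tert-butyl 2-{3-(benzyloxy)-6-[4-(benzyloxy)-2-methoxybenzoyl]-2,4-dimethoxyphenyl}-5-[3,4-bis(benzyloxy)phenyl]-3-oxopentanoate
Product: 17 1-{3-(benzyloxy)-6-[4-(benzyloxy)-2-methoxybenzoyl]-2,4-dimethoxyphenyl}-4-[3,4-bis(benzyloxy)phenyl]butan-2-one, via β-keto acid 16 (not isolated)
Conditions: CF3CO2H/CH2Cl2 (1:3), 0 °C to rt; concentrate; toluene, 80 °C; aq. NaHCO3 wash
Reagents that add atoms: none
Why: Acidolysis of the tert-butyl ester (E1 loss of isobutene) followed by decarboxylation of the β-keto acid through its cyclic six-membered transition state; aryl benzyl ethers tolerate CF3CO2H at room temperature.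

Step 12
Reactants: 17 1-{3-(benzyloxy)-6-[4-(benzyloxy)-2-methoxybenzoyl]-2,4-dimethoxyphenyl}-4-[3,4-bis(benzyloxy)phenyl]butan-2-one
Product: 19 7-(benzyloxy)-4-[4-(benzyloxy)-2-methoxyphenyl]-3-[3,4-bis(benzyloxy)benzyl]-6,8-dimethoxynaphthalen-2-ol, via aldol adduct 18 (not isolated)
Conditions: KOt-Bu (3 equiv), THF/t-BuOH, 50 °C, argon; then aq. HCl
Reagents that add atoms: none
Why: Intramolecular aldol condensation: enolisation at the benzylic CH2 is reversible and cannot cyclise, whereas the enolate on the other side closes a six-membered ring onto the diaryl ketone, and E1cB dehydration plus tautomerisation gives the aromatic naphthoxide irreversibly; both transient centres of 18 are destroyed.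

Step 13
Reactants: 19 7-(benzyloxy)-4-[4-(benzyloxy)-2-methoxyphenyl]-3-[3,4-bis(benzyloxy)benzyl]-6,8-dimethoxynaphthalen-2-ol
Product: 20 3-(3,4-dihydroxybenzyl)-4-(4-hydroxy-2-methoxyphenyl)-6,8-dimethoxynaphthalene-2,7-diol (CNP0000244.0)
Conditions: H2 (1 atm), 10% Pd/C, EtOAc/MeOH, rt; work up under argon
Reagents that add atoms: none
Why: Catalytic hydrogenolysis removes all four aryl benzyl ethers, while the naphthalene, the three methyl ethers and the diarylmethane CH2 are inert at 1 atm.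

## Compound list

1 | syringaldehyde (4-hydroxy-3,5-dimethoxybenzaldehyde) | COc1cc(C=O)cc(OC)c1O | starting material
2 | 4-(benzyloxy)-3,5-dimethoxybenzaldehyde | COc1cc(C=O)cc(OC)c1OCc1ccccc1 | intermediate
3 | 4-(benzyloxy)-2-bromo-3,5-dimethoxybenzaldehyde | COc1cc(C=O)c(Br)c(OC)c1OCc1ccccc1 | intermediate
4 | 4-bromo-3-methoxyphenol | COc1cc(O)ccc1Br | starting material
5 | 4-(benzyloxy)-1-bromo-2-methoxybenzene | COc1cc(OCc2ccccc2)ccc1Br | intermediate
6 | [4-(benzyloxy)-2-methoxyphenyl]lithium (not isolated) | COc1cc(OCc2ccccc2)ccc1[Li] | intermediate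
7 | [4-(benzyloxy)-2-bromo-3,5-dimethoxyphenyl][4-(benzyloxy)-2-methoxyphenyl]methanol, racemic | COc1cc(C(O)c2ccc(OCc3ccccc3)cc2OC)c(Br)c(OC)c1OCc1ccccc1 | intermediate
8 | [4-(benzyloxy)-2-bromo-3,5-dimethoxyphenyl][4-(benzyloxy)-2-methoxyphenyl]methanone | COc1cc(C(=O)c2ccc(OCc3ccccc3)cc2OC)c(Br)c(OC)c1OCc1ccccc1 | intermediate
9 | tert-butyl 2-{3-(benzyloxy)-6-[4-(benzyloxy)-2-methoxybenzoyl]-2,4-dimethoxyphenyl}acetate | COc1cc(C(=O)c2ccc(OCc3ccccc3)cc2OC)c(CC(=O)OC(C)(C)C)c(OC)c1OCc1ccccc1 | intermediate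
10 | 3-(3,4-dihydroxyphenyl)propanoic acid | OC(=O)CCc1ccc(O)c(O)c1 | starting material
11 | benzyl 3-[3,4-bis(benzyloxy)phenyl]propanoate | O=C(CCc1ccc(OCc2ccccc2)c(OCc2ccccc2)c1)OCc1ccccc1 | intermediate
12 | 3-[3,4-bis(benzyloxy)phenyl]propanoic acid | OC(=O)CCc1ccc(OCc2ccccc2)c(OCc2ccccc2)c1 | intermediate
13 | 3-[3,4-bis(benzyloxy)phenyl]propanoyl chloride | ClC(=O)CCc1ccc(OCc2ccccc2)c(OCc2ccccc2)c1 | intermediate
14 | lithium enolate of 9 (not isolated; enolate geometry unspecified) | COc1cc(C(=O)c2ccc(OCc3ccccc3)cc2OC)c(C=C(O[Li])OC(C)(C)C)c(OC)c1OCc1ccccc1 | intermediate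
15 | tert-butyl 2-{3-(benzyloxy)-6-[4-(benzyloxy)-2-methoxybenzoyl]-2,4-dimethoxyphenyl}-5-[3,4-bis(benzyloxy)phenyl]-3-oxopentanoate, racemic | COc1cc(C(=O)c2ccc(OCc3ccccc3)cc2OC)c(C(C(=O)OC(C)(C)C)C(=O)CCc2ccc(OCc3ccccc3)c(OCc3ccccc3)c2)c(OC)c1OCc1ccccc1 | intermediate
16 | 2-{3-(benzyloxy)-6-[4-(benzyloxy)-2-methoxybenzoyl]-2,4-dimethoxyphenyl}-5-[3,4-bis(benzyloxy)phenyl]-3-oxopentanoic acid, racemic (not isolated) | COc1cc(C(=O)c2ccc(OCc3ccccc3)cc2OC)c(C(C(=O)O)C(=O)CCc2ccc(OCc3ccccc3)c(OCc3ccccc3)c2)c(OC)c1OCc1ccccc1 | intermediate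
17 | 1-{3-(benzyloxy)-6-[4-(benzyloxy)-2-methoxybenzoyl]-2,4-dimethoxyphenyl}-4-[3,4-bis(benzyloxy)phenyl]butan-2-one | COc1cc(C(=O)c2ccc(OCc3ccccc3)cc2OC)c(CC(=O)CCc2ccc(OCc3ccccc3)c(OCc3ccccc3)c2)c(OC)c1OCc1ccccc1 | intermediate
18 | 7-(benzyloxy)-4-[4-(benzyloxy)-2-methoxyphenyl]-3-[3,4-bis(benzyloxy)benzyl]-4-hydroxy-6,8-dimethoxy-3,4-dihydronaphthalen-2(1H)-one, mixture of racemic diastereomers (not isolated) | COc1cc2c(c(OC)c1OCc1ccccc1)CC(=O)C(Cc1ccc(OCc3ccccc3)c(OCc3ccccc3)c1)C2(O)c1ccc(OCc2ccccc2)cc1OC | intermediate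
19 | 7-(benzyloxy)-4-[4-(benzyloxy)-2-methoxyphenyl]-3-[3,4-bis(benzyloxy)benzyl]-6,8-dimethoxynaphthalen-2-ol | COc1cc2c(-c3ccc(OCc4ccccc4)cc3OC)c(Cc3ccc(OCc4ccccc4)c(OCc4ccccc4)c3)c(O)cc2c(OC)c1OCc1ccccc1 | intermediate
20 | 3-(3,4-dihydroxybenzyl)-4-(4-hydroxy-2-methoxyphenyl)-6,8-dimethoxynaphthalene-2,7-diol (no stereocentre) | COc1cc(O)ccc1-c1c(Cc2ccc(O)c(O)c2)c(O)cc2c(OC)c(O)c(OC)cc12 | target

## Summary

Total step count: 13.
Longest linear sequence: 9 steps (steps 1, 2, 4, 5, 6, 10, 11, 12, 13, from syringaldehyde).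

Three steps most likely to fail, each with a fallback:

**Step 6** (cross-coupling at a bromide flanked by a methoxy group and the aroyl group). The fallback sets out from 8 and builds the acetate arm by allylation and oxidative degradation instead of enolate arylation. Stille coupling of 8 with allyltributylstannane (Pd(PPh3)4, CsF, dioxane, 100 °C) gives [2-allyl-4-(benzyloxy)-3,5-dimethoxyphenyl][4-(benzyloxy)-2-methoxyphenyl]methanone F1. Lemieux–Johnson cleavage (OsO4 cat., NaIO4, 2,6-lutidine, dioxane/H2O) gives 2-{3-(benzyloxy)-6-[4-(benzyloxy)-2-methoxybenzoyl]-2,4-dimethoxyphenyl}acetaldehyde F2. Pinnick oxidation (NaClO2, NaH2PO4, 2-methyl-2-butene, t-BuOH/H2O) gives 2-{3-(benzyloxy)-6-[4-(benzyloxy)-2-methoxybenzoyl]-2,4-dimethoxyphenyl}acetic acid F3. Esterification with tert-butyl 2,2,2-trichloroacetimidate and cat. BF3·OEt2 in CH2Cl2 comes back to the route at 9.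

**Step 10** (O-acylation or ketene formation may compete with C-acylation of the hindered enolate). The fallback sets out from 9 and 11 and replaces the acylation by an aldol addition and oxidation. i-Bu2AlH (1.05 equiv, CH2Cl2, −78 °C) reduces 11 to 3-[3,4-bis(benzyloxy)phenyl]propanal F4. Lithium enolate 14 (from 9, LiN(SiMe3)2, THF, −78 °C) adds to this aldehyde to give tert-butyl 2-{3-(benzyloxy)-6-[4-(benzyloxy)-2-methoxybenzoyl]-2,4-dimethoxyphenyl}-5-[3,4-bis(benzyloxy)phenyl]-3-hydroxypentanoate F5 as a mixture of racemic diastereomers. Dess–Martin oxidation of the secondary alcohol comes back to the route at 15.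

**Step 12** (the electron-rich, hindered diaryl ketone is a poor aldol acceptor). The fallback sets out from 15 and keeps the ester as an activating group so that a far more nucleophilic dianion performs the ring closure.
- Lithium 2,2,6,6-tetramethylpiperidide (2.2 equiv, THF, −78 to 0 °C) gives the dilithium dianion of 15 F6.
- Its terminal carbanion adds to the diaryl ketone to give, after aq. NH4Cl, tert-butyl 7-(benzyloxy)-4-[4-(benzyloxy)-2-methoxyphenyl]-3-[3,4-bis(benzyloxy)benzyl]-4-hydroxy-6,8-dimethoxy-2-oxo-1,2,3,4-tetrahydronaphthalene-1-carboxylate F7.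
- Cat. TsOH (CH2Cl2, rt) dehydrates and aromatises it to tert-butyl 7-(benzyloxy)-4-[4-(benzyloxy)-2-methoxyphenyl]-3-[3,4-bis(benzyloxy)benzyl]-2-hydroxy-6,8-dimethoxynaphthalene-1-carboxylate F8.
- CF3CO2H/CH2Cl2 then gives 7-(benzyloxy)-4-[4-(benzyloxy)-2-methoxyphenyl]-3-[3,4-bis(benzyloxy)benzyl]-2-hydroxy-6,8-dimethoxynaphthalene-1-carboxylic acid F9.
- F9 decarboxylates on warming in toluene and comes back to the route at 19.

## Further compounds

F1 | step 6 | [2-allyl-4-(benzyloxy)-3,5-dimethoxyphenyl][4-(benzyloxy)-2-methoxyphenyl]methanone | COc1cc(C(=O)c2ccc(OCc3ccccc3)cc2OC)c(CC=C)c(OC)c1OCc1ccccc1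
F2 | step 6 | 2-{3-(benzyloxy)-6-[4-(benzyloxy)-2-methoxybenzoyl]-2,4-dimethoxyphenyl}acetaldehyde | COc1cc(C(=O)c2ccc(OCc3ccccc3)cc2OC)c(CC=O)c(OC)c1OCc1ccccc1
F3 | step 6 | 2-{3-(benzyloxy)-6-[4-(benzyloxy)-2-methoxybenzoyl]-2,4-dimethoxyphenyl}acetic acid | COc1cc(C(=O)c2ccc(OCc3ccccc3)cc2OC)c(CC(=O)O)c(OC)c1OCc1ccccc1
F4 | step 10 | 3-[3,4-bis(benzyloxy)phenyl]propanal | O=CCCc1ccc(OCc2ccccc2)c(OCc2ccccc2)c1
F5 | step 10 | tert-butyl 2-{3-(benzyloxy)-6-[4-(benzyloxy)-2-methoxybenzoyl]-2,4-dimethoxyphenyl}-5-[3,4-bis(benzyloxy)phenyl]-3-hydroxypentanoate, mixture of racemic diastereomers | COc1cc(C(=O)c2ccc(OCc3ccccc3)cc2OC)c(C(C(=O)OC(C)(C)C)C(O)CCc2ccc(OCc3ccccc3)c(OCc3ccccc3)c2)c(OC)c1OCc1ccccc1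
F6 | step 12 | dilithium dianion of 15 | [Li+].[Li+].COc1cc(C(=O)c2ccc(OCc3ccccc3)cc2OC)c(C(C(=O)OC(C)(C)C)=C([O-])[CH-]Cc2ccc(OCc3ccccc3)c(OCc3ccccc3)c2)c(OC)c1OCc1ccccc1
F7 | step 12 | tert-butyl 7-(benzyloxy)-4-[4-(benzyloxy)-2-methoxyphenyl]-3-[3,4-bis(benzyloxy)benzyl]-4-hydroxy-6,8-dimethoxy-2-oxo-1,2,3,4-tetrahydronaphthalene-1-carboxylate, mixture of racemic diastereomers | COc1cc2c(c(OC)c1OCc1ccccc1)C(C(=O)OC(C)(C)C)C(=O)C(Cc1ccc(OCc3ccccc3)c(OCc3ccccc3)c1)C2(O)c1ccc(OCc2ccccc2)cc1OC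
F8 | step 12 | tert-butyl 7-(benzyloxy)-4-[4-(benzyloxy)-2-methoxyphenyl]-3-[3,4-bis(benzyloxy)benzyl]-2-hydroxy-6,8-dimethoxynaphthalene-1-carboxylate | COc1cc2c(-c3ccc(OCc4ccccc4)cc3OC)c(Cc3ccc(OCc4ccccc4)c(OCc4ccccc4)c3)c(O)c(C(=O)OC(C)(C)C)c2c(OC)c1OCc1ccccc1
F9 | step 12 | 7-(benzyloxy)-4-[4-(benzyloxy)-2-methoxyphenyl]-3-[3,4-bis(benzyloxy)benzyl]-2-hydroxy-6,8-dimethoxynaphthalene-1-carboxylic acid | COc1cc2c(-c3ccc(OCc4ccccc4)cc3OC)c(Cc3ccc(OCc4ccccc4)c(OCc4ccccc4)c3)c(O)c(C(=O)O)c2c(OC)c1OCc1ccccc1
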